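**Assumption:** the target has no stereocentre, so no enantiocontrol is needed; it is made exactly as drawn, as the free hydrogen sulfate, liberated from its stable sodium salt only in the last step.

## Retrosynthetic overview

1. Target ⇐ protonation of its sodium salt ⇐ hydrogenolysis of the 5,7-di-O-benzyl sulfate ⇐ sulfation of the only free hydroxyl (C3–OH) of 5,7-di-O-benzylkaempferide.
2. C3–OH ⇐ epoxidation and isomerisation of 5,7-bis(benzyloxy)-4'-methoxyflavone at C2=C3.
3. Ring C ⇐ oxidative cyclisation (oxa-Michael, then dehydrogenation) of a 2'-hydroxychalcone.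
4. Chalcone ⇐ Claisen–Schmidt aldol condensation of 4',6'-bis(benzyloxy)-2'-hydroxyacetophenone with 4-methoxybenzaldehyde (key C–C bond, the future C2–C3).
5. Ring order: rings A and B are bought in; ring C is the only ring formed (step 3).

## Route

**Step 1**
Reactants: 1 2',4',6'-trihydroxyacetophenone
Product: 2 1-[2,4-bis(benzyloxy)-6-hydroxyphenyl]ethan-1-one
Conditions: BnBr (2.1 equiv), K2CO3 (2.2 equiv), DMF, 0 °C to rt, 16 h
Reagents that add atoms: benzyl bromide, BrCc1ccccc1
Why: Williamson ether synthesis in which the 4-OH and one ortho OH are alkylated, while the last ortho OH stays free because it is hydrogen-bonded to the acetyl carbonyl and only about two equivalents of halide are used.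

**Step 2**
Reactants: 2 1-[2,4-bis(benzyloxy)-6-hydroxyphenyl]ethan-1-one; 3 4-methoxybenzaldehyde
Product: 5 (E)-1-[2,4-bis(benzyloxy)-6-hydroxyphenyl]-3-(4-methoxyphenyl)prop-2-en-1-one, via aldol adduct 4 (not isolated)
Conditions: KOH (50% aq, excess), EtOH/THF, rt, 36 h
Reagents that add atoms: none
Why: Claisen–Schmidt (crossed aldol) condensation in which the ketone enolate adds to the non-enolisable aldehyde and the β-hydroxy ketone loses water by E1cB to the thermodynamically favoured E-chalcone, so no stereocentre survives.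

**Step 3**
Reactants: 5 (E)-1-[2,4-bis(benzyloxy)-6-hydroxyphenyl]-3-(4-methoxyphenyl)prop-2-en-1-one
Product: 7 5,7-bis(benzyloxy)-4'-methoxyflavone, via flavanone 6 (not isolated)
Conditions: I2 (0.1 equiv), DMSO, 130 °C, 3 h; aq Na2S2O3 wash
Reagents that add atoms: none
Why: I2/DMSO oxidative cyclisation in which intramolecular oxa-Michael addition of the 2'-phenol gives the flavanone, which is α-iodinated and loses HI to the flavone while DMSO reoxidises HI to I2; benzyl ethers tolerate the catalytic iodine.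

**Step 4**
Reactants: 7 5,7-bis(benzyloxy)-4'-methoxyflavone
Product: 9 5,7-bis(benzyloxy)-3-hydroxy-4'-methoxyflavone, via epoxyflavanone 8 (not isolated)
Conditions: DMDO (ca. 0.07 M in acetone, 2.5 equiv), CH2Cl2, 0 °C to rt, 12 h; then p-TsOH·H2O (0.1 equiv), CH2Cl2, rt, 1 h
Reagents that add atoms: dimethyldioxirane (DMDO), CC1(C)OO1
Why: dimethyldioxirane epoxidation of the enol-ether-like C2=C3 bond followed by acid-catalysed epoxide opening and proton loss to the 3-hydroxyflavone, which destroys both stereocentres of the racemic epoxide.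

**Step 5**
Reactants: 9 5,7-bis(benzyloxy)-3-hydroxy-4'-methoxyflavone
Product: 10 sodium 5,7-bis(benzyloxy)-4'-methoxyflavon-3-yl sulfate
Conditions: SO3·pyridine (5 equiv), pyridine, 50 °C, 6 h; then aq NaHCO3 to pH 8; C18 or Sephadex LH-20 chromatography
Reagents that add atoms: sulfur trioxide–pyridine complex, O=S(=O)([O-])[n+]1ccccc1; sodium hydrogen carbonate, [Na+].OC(=O)[O-]
Why: O-sulfation with an SO3–amine complex, regioselective because C3–OH is the only free hydroxyl, with bicarbonate work-up giving the base-stable sodium aryl sulfate.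

**Step 6**
Reactants: 10 sodium 5,7-bis(benzyloxy)-4'-methoxyflavon-3-yl sulfate
Product: 11 sodium kaempferide 3-O-sulfate (sodium 5,7-dihydroxy-4'-methoxyflavon-3-yl sulfate)
Conditions: H2 (1 atm), Pd/C (10% palladium on carbon), MeOH/THF 1:1, rt, 3 h; filter
Reagents that add atoms: none
Why: catalytic hydrogenolysis of benzyl aryl ethers under neutral, amine-free conditions, which leaves the sulfate monoester salt, the methyl ether and the tetrasubstituted C2=C3 bond untouched.

**Step 7**
Reactants: 11 sodium kaempferide 3-O-sulfate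
Product: 12 kaempferide 3-O-sulfate (5,7-dihydroxy-4'-methoxyflavon-3-yl hydrogen sulfate)
Conditions: HCl (1.00 equiv, 0.1 M aq), H2O/MeOH, 0 °C, 5 min; C18 cartridge (H2O, then MeOH); freeze-dry
Reagents that add atoms: none
Why: simple acidification (proton-for-sodium exchange) at low temperature, where the aryl sulfate monoester hydrolyses only slowly, followed by reversed-phase desalting and freeze-drying to the free acid.

## Compound list

1 | 1-(2,4,6-trihydroxyphenyl)ethan-1-one (2',4',6'-trihydroxyacetophenone) | CC(=O)c1c(O)cc(O)cc1O | starting material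
2 | 1-[2,4-bis(benzyloxy)-6-hydroxyphenyl]ethan-1-one | CC(=O)c1c(O)cc(OCc2ccccc2)cc1OCc1ccccc1 | intermediate
3 | 4-methoxybenzaldehyde | COc1ccc(C=O)cc1 | starting material
4 | racemic 1-[2,4-bis(benzyloxy)-6-hydroxyphenyl]-3-hydroxy-3-(4-methoxyphenyl)propan-1-one (aldol adduct, not isolated) | COc1ccc(cc1)C(O)CC(=O)c1c(O)cc(OCc2ccccc2)cc1OCc1ccccc1 | intermediate
5 | (E)-1-[2,4-bis(benzyloxy)-6-hydroxyphenyl]-3-(4-methoxyphenyl)prop-2-en-1-one (chalcone) | COc1ccc(/C=C/C(=O)c2c(O)cc(OCc3ccccc3)cc2OCc2ccccc2)cc1 | intermediate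
6 | racemic 5,7-bis(benzyloxy)-4'-methoxyflavanone (not isolated) | COc1ccc(cc1)C1CC(=O)c2c(OCc3ccccc3)cc(OCc3ccccc3)cc2O1 | intermediate
7 | 5,7-bis(benzyloxy)-4'-methoxyflavone | COc1ccc(cc1)-c1cc(=O)c2c(OCc3ccccc3)cc(OCc3ccccc3)cc2o1 | intermediate
8 | racemic cis-fused 5,7-bis(benzyloxy)-4'-methoxyflavone 2,3-epoxide (one enantiomer drawn, not isolated) | COc1ccc(cc1)[C@@]12O[C@@H]1C(=O)c1c(OCc3ccccc3)cc(OCc3ccccc3)cc1O2 | intermediate
9 | 5,7-bis(benzyloxy)-3-hydroxy-4'-methoxyflavone | COc1ccc(cc1)-c1oc2cc(OCc3ccccc3)cc(OCc3ccccc3)c2c(=O)c1O | intermediate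
10 | sodium 5,7-bis(benzyloxy)-4'-methoxyflavon-3-yl sulfate | COc1ccc(cc1)-c1oc2cc(OCc3ccccc3)cc(OCc3ccccc3)c2c(=O)c1OS(=O)(=O)[O-].[Na+] | intermediate
11 | sodium kaempferide 3-O-sulfate | COc1ccc(cc1)-c1oc2cc(O)cc(O)c2c(=O)c1OS(=O)(=O)[O-].[Na+] | intermediate
12 | kaempferide 3-O-sulfate | COc1ccc(-c2oc3cc(O)cc(O)c3c(=O)c2OS(=O)(=O)O)cc1 | target

## Summary and fallbacks

Total step count: 7. Longest linear sequence: 7 steps (from 1).

The three steps most likely to fail:

**Step 5 (sulfation of the hydrogen-bonded 3-OH, and isolation of the salt).** The fallback sets out from 9 and comes back at 10. Flavonol 9 is treated with 2,2,2-trichloroethyl chlorosulfate, Et3N and DMAP in THF to give the neutral, silica-stable 5,7-bis(benzyloxy)-4'-methoxyflavon-3-yl 2,2,2-trichloroethyl sulfate F4. The trichloroethyl group is then removed reductively with Zn dust and HCO2NH4 in MeOH at rt to give ammonium 5,7-bis(benzyloxy)-4'-methoxyflavon-3-yl sulfate F5. Evaporation of F5 from aqueous NaHCO3 drives off ammonia and gives 10. This replaces direct sulfation by a protected sulfate diester that can be purified like an ordinary organic compound.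

**Step 4 (dimethyldioxirane epoxidation; incomplete conversion or benzylic over-oxidation).** The fallback sets out from 7 and comes back at 9. Flavone 7 is deprotonated at C3 with LiN(iPr)2 in THF at −78 °C to give 5,7-bis(benzyloxy)-3-lithio-4'-methoxyflavone F2. F2 is trapped with B(OMe)3 as dimethyl [5,7-bis(benzyloxy)-2-(4-methoxyphenyl)-4-oxo-4H-chromen-3-yl]boronate F3. F3 is oxidised in the same flask with H2O2/AcOH at 0 °C to 9. This swaps electrophilic oxygen transfer for C3 metalation, borylation and C–B oxidation.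

**Step 1 (selective dibenzylation; tri-O- and C-benzylated by-products).** The fallback sets out from 1 and comes back at 2. Compound 1 is exhaustively benzylated (BnBr 3.5 equiv, K2CO3, DMF, 70 °C) to 1-[2,4,6-tris(benzyloxy)phenyl]ethan-1-one F1. One of the two equivalent ortho benzyl ethers is then cleaved by chelation-controlled debenzylation with MgBr2·OEt2 in toluene/Et2O at reflux, giving 2. This replaces statistical partial alkylation by full protection and a carbonyl-directed single deprotection.

## Further compounds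

F1 | step 1 | 1-[2,4,6-tris(benzyloxy)phenyl]ethan-1-one | CC(=O)c1c(OCc2ccccc2)cc(OCc2ccccc2)cc1OCc1ccccc1
F2 | step 4 | 5,7-bis(benzyloxy)-3-lithio-4'-methoxyflavone | [Li]c1c(-c2ccc(OC)cc2)oc2cc(OCc3ccccc3)cc(OCc3ccccc3)c2c1=O
F3 | step 4 | dimethyl [5,7-bis(benzyloxy)-2-(4-methoxyphenyl)-4-oxo-4H-chromen-3-yl]boronate | COB(OC)c1c(-c2ccc(OC)cc2)oc2cc(OCc3ccccc3)cc(OCc3ccccc3)c2c1=O
F4 | step 5 | 5,7-bis(benzyloxy)-4'-methoxyflavon-3-yl 2,2,2-trichloroethyl sulfate | COc1ccc(cc1)-c1oc2cc(OCc3ccccc3)cc(OCc3ccccc3)c2c(=O)c1OS(=O)(=O)OCC(Cl)(Cl)Cl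
F5 | step 5 | ammonium 5,7-bis(benzyloxy)-4'-methoxyflavon-3-yl sulfate | COc1ccc(cc1)-c1oc2cc(OCc3ccccc3)cc(OCc3ccccc3)c2c(=O)c1OS(=O)(=O)[O-].[NH4+]
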